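## Retrosynthetic overview

1. Target ⇐ its achiral ring-opened (seco) isomer, a 3-(1,2-disubstituted vinyl)-4-hydroxypyranone: the last step closes ring B (dihydrofuran) by forming the C2–O1 bond enantioselectively, setting C2 and C3 together.
2. Seco isomer ⇐ racemic trans tetramethyl ether of the target: global O-demethylation, then base-induced opening of ring B (stereochemistry erased on purpose).
3. Racemic tetramethyl ether ⇐ two styrylpyranones by Mn(OAc)3 oxidative [3+2] annulation (C3–C3a bond and a first, racemic ring B).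
4. Styrylpyranones ⇐ 6-methylpyranones + 4-methoxybenzaldehyde / 3,4-dimethoxybenzaldehyde by aldol condensation.
5. Ring order: ring A (fused pyranone) and ring C (pendant pyranone) are bought intact; ring B is made racemic, opened, and re-made as the single enantiomer in the final step.

The enantiomer of the acid in step 5 that gives (2S,3S) is chosen by trial. The trisubstituted alkene of the seco isomer is used as an E/Z mixture, since both isomers give the same quinone methide.

## Route

Step 1
Reactants: 1 4-hydroxy-6-methyl-2H-pyran-2-one; 2 4-methoxybenzaldehyde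
Product: 4 4-hydroxy-6-[(E)-2-(4-methoxyphenyl)ethenyl]-2H-pyran-2-one, via aldol adduct 3 (not isolated)
Conditions: LiN(i-Pr)2 (2.3 equiv), THF, −78 °C; 2, −78 → −20 °C; aq. HCl; then TsOH·H2O (10 mol %), toluene, 90 °C
Reagents that add atoms: none
Why: Dianion aldol addition of the 6-methyl group of 1 (O-lithiation, then C-lithiation at the methyl) to 2, followed by acid-catalysed dehydration of the 4-methoxybenzylic alcohol (aldol condensation), gives the conjugated E-styrylpyranone with no stereocenter.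

Step 2
Reactants: 5 4-methoxy-6-methyl-2H-pyran-2-one; 6 3,4-dimethoxybenzaldehyde
Product: 8 6-[(E)-2-(3,4-dimethoxyphenyl)ethenyl]-4-methoxy-2H-pyran-2-one, via aldol adduct 7 (not isolated)
Conditions: Mg(OMe)2 (2 equiv), MeOH, reflux, 12 h; aq. HCl
Reagents that add atoms: none
Why: Mg(OMe)2-mediated vinylogous aldol condensation at the 6-methyl group (the classical kavalactone synthesis) gives the E-alkene by thermodynamic elimination; the 4-methoxy group keeps ring C from acting as a 1,3-dicarbonyl in step 3.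

Step 3
Reactants: 4 4-hydroxy-6-[(E)-2-(4-methoxyphenyl)ethenyl]-2H-pyran-2-one; 8 6-[(E)-2-(3,4-dimethoxyphenyl)ethenyl]-4-methoxy-2H-pyran-2-one (3 equiv)
Product: 9 rac-(2S,3S)-2-(3,4-dimethoxyphenyl)-3-(4-methoxy-2-oxo-2H-pyran-6-yl)-6-[(E)-2-(4-methoxyphenyl)ethenyl]-2,3-dihydro-4H-furo[3,2-c]pyran-4-one (racemic trans)
Conditions: Mn(OAc)3·2H2O (2.4 equiv), Cu(OAc)2·H2O (20 mol %), AcOH, 70 °C, N2; 4 added over 3 h; excess 8 recovered
Reagents that add atoms: none
Why: Oxidative radical [3+2] annulation of a 1,3-dicarbonyl with an alkene by trivalent manganese: the electrophilic C3 radical of 4 adds to the alkene carbon of 8 next to ring C, the 3,4-dimethoxybenzylic radical is oxidised by divalent copper and trapped by the ring A oxygen anti to the ring C substituent (trans, racemic on purpose), and slow addition of 4 into excess 8 suppresses attack on the styryl group of 4.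

Step 4
Reactants: 9 rac-(2S,3S)-2-(3,4-dimethoxyphenyl)-3-(4-methoxy-2-oxo-2H-pyran-6-yl)-6-[(E)-2-(4-methoxyphenyl)ethenyl]-2,3-dihydro-4H-furo[3,2-c]pyran-4-one
Product: 11 3-[2-(3,4-dihydroxyphenyl)-1-(4-hydroxy-2-oxo-2H-pyran-6-yl)ethenyl]-4-hydroxy-6-[(E)-2-(4-hydroxyphenyl)ethenyl]-2H-pyran-2-one (E/Z mixture at the trisubstituted alkene), via racemic pentahydroxy dihydrofuran 10 (not isolated)
Conditions: BBr3 (12 equiv), CH2Cl2, −78 °C → rt; MeOH, −78 °C, evaporate; then KOt-Bu (10 equiv), degassed DMF, 0 °C → rt, argon, 1 h; AcOH (12 equiv), −20 °C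
Reagents that add atoms: none
Why: Lewis acid ether cleavage (BBr3 demethylation of the three aryl methyl ethers and the vinylogous methyl ester) followed by base-induced retro-oxa-1,6-addition: the 4-phenoxide expels the ring A enolate to a quinone methide that tautomerises to the stilbene, which is the sink in strong base because the open form carries one more acidic OH, and both stereocenters are erased so that any ring-B scrambling under BBr3 is harmless.

Step 5
Reactants: 11 3-[2-(3,4-dihydroxyphenyl)-1-(4-hydroxy-2-oxo-2H-pyran-6-yl)ethenyl]-4-hydroxy-6-[(E)-2-(4-hydroxyphenyl)ethenyl]-2H-pyran-2-one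
Product: 13 (2S,3S)-2-(3,4-dihydroxyphenyl)-3-(4-hydroxy-2-oxo-2H-pyran-6-yl)-6-[(E)-2-(4-hydroxyphenyl)ethenyl]-2,3-dihydro-4H-furo[3,2-c]pyran-4-one, via quinone methide 12 (not isolated)
Conditions: enantiopure N-triflylphosphoramide of 3,3'-bis(2,4,6-triisopropylphenyl)-1,1'-bi-2-naphthol, [3,3'-(2,4,6-i-Pr3C6H2)2-BINOL]P(=O)NHSO2CF3 (10 mol %, of the appropriate hand), EtOAc (0.01 M), 0 °C → rt, argon, dark, 24–48 h; filtration through C18 with 0.1 % HCO2H in MeCN/H2O, kept cold and free of base
Reagents that add atoms: none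
Why: Proposed new method: chiral Brønsted acid catalysed enantioselective cycloisomerisation of a 4-hydroxystilbene-type seco alkene, in which the acid protonates the alkene carbon bearing rings A and C to give the p-quinone methide 12 hydrogen-bonded to the chiral phosphoramide anion, 12 racemises through 11, and the ring A enol oxygen then adds to the benzylic carbon (C2–O1 bond) inside the chiral ion pair, selecting one enantiomer of 12 and the face anti to ring C so that C3 (by protonation) and C2 (by C–O bond formation) are set together as trans-(2S,3S); the closest known reaction type is the chiral phosphoric acid catalysed 1,6-addition of O-nucleophiles to p-quinone methides formed in situ, together with asymmetric intramolecular hydroalkoxylation of alkenes by confined chiral Brønsted acids.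

## Compound list

1 | 4-hydroxy-6-methyl-2H-pyran-2-one | Cc1cc(O)cc(=O)o1 | starting material
2 | 4-methoxybenzaldehyde | COc1ccc(C=O)cc1 | starting material
3 | 4-hydroxy-6-[2-hydroxy-2-(4-methoxyphenyl)ethyl]-2H-pyran-2-one (racemic aldol adduct) | COc1ccc(C(O)Cc2cc(O)cc(=O)o2)cc1 | intermediate (not isolated)
4 | 4-hydroxy-6-[(E)-2-(4-methoxyphenyl)ethenyl]-2H-pyran-2-one | COc1ccc(/C=C/c2cc(O)cc(=O)o2)cc1 | intermediate
5 | 4-methoxy-6-methyl-2H-pyran-2-one | COc1cc(C)oc(=O)c1 | starting material
6 | 3,4-dimethoxybenzaldehyde | COc1ccc(C=O)cc1OC | starting material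
7 | 6-[2-(3,4-dimethoxyphenyl)-2-hydroxyethyl]-4-methoxy-2H-pyran-2-one (racemic aldol adduct) | COc1cc(CC(O)c2ccc(OC)c(OC)c2)oc(=O)c1 | intermediate (not isolated)
8 | 6-[(E)-2-(3,4-dimethoxyphenyl)ethenyl]-4-methoxy-2H-pyran-2-one | COc1cc(/C=C/c2ccc(OC)c(OC)c2)oc(=O)c1 | intermediate
9 | rac-(2S,3S)-2-(3,4-dimethoxyphenyl)-3-(4-methoxy-2-oxo-2H-pyran-6-yl)-6-[(E)-2-(4-methoxyphenyl)ethenyl]-2,3-dihydro-4H-furo[3,2-c]pyran-4-one (racemic trans; one enantiomer drawn, mirror image present in equal amount) | O=c1cc(OC)cc([C@H]2c3c(cc(/C=C/c4ccc(OC)cc4)oc3=O)O[C@@H]2c2ccc(OC)c(OC)c2)o1 | intermediate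
10 | rac-(2S,3S)-2-(3,4-dihydroxyphenyl)-3-(4-hydroxy-2-oxo-2H-pyran-6-yl)-6-[(E)-2-(4-hydroxyphenyl)ethenyl]-2,3-dihydro-4H-furo[3,2-c]pyran-4-one (racemic trans; one enantiomer drawn, mirror image present in equal amount) | O=c1cc(O)cc([C@H]2c3c(cc(/C=C/c4ccc(O)cc4)oc3=O)O[C@@H]2c2ccc(O)c(O)c2)o1 | intermediate (not isolated)
11 | 3-[2-(3,4-dihydroxyphenyl)-1-(4-hydroxy-2-oxo-2H-pyran-6-yl)ethenyl]-4-hydroxy-6-[(E)-2-(4-hydroxyphenyl)ethenyl]-2H-pyran-2-one (seco isomer, E/Z mixture at the trisubstituted alkene) | O=c1cc(O)cc(C(=Cc2ccc(O)c(O)c2)c2c(O)cc(/C=C/c3ccc(O)cc3)oc2=O)o1 | intermediate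
12 | 4-hydroxy-3-[2-(3-hydroxy-4-oxocyclohexa-2,5-dien-1-ylidene)-1-(4-hydroxy-2-oxo-2H-pyran-6-yl)ethyl]-6-[(E)-2-(4-hydroxyphenyl)ethenyl]-2H-pyran-2-one (p-quinone methide, racemic at the sp3 carbon) | O=c1cc(O)cc(C(C=C2C=CC(=O)C(O)=C2)c2c(O)cc(/C=C/c3ccc(O)cc3)oc2=O)o1 | intermediate (not isolated)
13 | (2S,3S)-2-(3,4-dihydroxyphenyl)-3-(4-hydroxy-2-oxo-2H-pyran-6-yl)-6-[(E)-2-(4-hydroxyphenyl)ethenyl]-2,3-dihydro-4H-furo[3,2-c]pyran-4-one | O=c1cc(O)cc([C@H]2c3c(cc(/C=C/c4ccc(O)cc4)oc3=O)O[C@@H]2c2ccc(O)c(O)c2)o1 | target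

## Step count and risks

Total steps: 5. Longest linear sequence: 4 (1 → 4 → 9 → 11 → 13, or equally 5 → 8 → 9 → 11 → 13).

Three steps most likely to fail:

**Step 5 (the proposed new reaction).** The alkene carries two pyranone rings and may be too weakly basic for the acid. The ethyl acetate needed to dissolve the pentaol may blunt the ion pairing. The ring A lactone oxygen could close instead of the 4-OH. The product can slowly racemise back through 12 if left with the acid, and opens in base.
Fallback, known chemistry: set out from compound 9. Demethylate with BBr3, quench with MeOH and work up under acid without the base treatment, which leaves the closed racemate 10 as an isolable solid. Resolve it by preparative HPLC on an amylose tris(3,5-dimethylphenylcarbamate) phase with an acidified eluent. This gives compound 13 directly, beside its mirror image (2R,3R)-2-(3,4-dihydroxyphenyl)-3-(4-hydroxy-2-oxo-2H-pyran-6-yl)-6-[(E)-2-(4-hydroxyphenyl)ethenyl]-2,3-dihydro-4H-furo[3,2-c]pyran-4-one F5. F5 can be racemised (KOt-Bu to 11, then catalytic TsOH recloses it to racemic 10) and resolved again. The fallback comes back to the route at compound 13.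

**Step 3 (cross-selectivity of the radical annulation).** The radical from 4 can also attack the styryl group of another molecule of 4 or of the product. Regiochemistry on the push–pull alkene of 8 rests on analogy with cinnamates and chalcones.
Fallback: set out from compounds 1 and 8. Run the same Mn(OAc)3·2H2O/Cu(OAc)2·H2O annulation with 1, which has no alkene, to give rac-(2S,3S)-2-(3,4-dimethoxyphenyl)-3-(4-methoxy-2-oxo-2H-pyran-6-yl)-6-methyl-2,3-dihydro-4H-furo[3,2-c]pyran-4-one F1. Treat F1 with LiN(i-Pr)2 (3.2 equiv) in THF at −78 °C: β-elimination opens ring B to 3-[2-(3,4-dimethoxyphenyl)-1-(4-methoxy-2-oxo-2H-pyran-6-yl)ethenyl]-4-hydroxy-6-methyl-2H-pyran-2-one F2 (as its dianion, not isolated). The 6-methyl group of F2 adds to 2 to give 3-[2-(3,4-dimethoxyphenyl)-1-(4-methoxy-2-oxo-2H-pyran-6-yl)ethenyl]-4-hydroxy-6-[2-hydroxy-2-(4-methoxyphenyl)ethyl]-2H-pyran-2-one F3. Dehydration with TsOH·H2O in toluene gives the seco tetramethyl ether 3-[2-(3,4-dimethoxyphenyl)-1-(4-methoxy-2-oxo-2H-pyran-6-yl)ethenyl]-4-hydroxy-6-[(E)-2-(4-methoxyphenyl)ethenyl]-2H-pyran-2-one F4; any 9 formed by acid reclosure converges as well. F4 is taken through the conditions of step 4, so the fallback comes back to the route at compound 11.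

**Step 4 (global demethylation and ring opening).** BBr3 must cleave four methyl ethers without destroying the electron-rich stilbene and benzylic ether. The open form 11 must survive acidification without reclosing to the racemate, which would lower the final ee.
Fallback: set out from compound 9 and replace the Lewis acid by nucleophilic dealkylation under basic conditions throughout: NaSEt (12 equiv) in degassed DMF at 110 °C under argon. The basic medium opens ring B by β-elimination and removes the four methyl groups by SN2 attack of thiolate, so 11 forms as its polyanion and never meets acid before the final AcOH quench at −20 °C. No new compound is isolated, and the fallback comes back to the route at compound 11.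

## Further compounds

F1 | step 3 | rac-(2S,3S)-2-(3,4-dimethoxyphenyl)-3-(4-methoxy-2-oxo-2H-pyran-6-yl)-6-methyl-2,3-dihydro-4H-furo[3,2-c]pyran-4-one (racemic trans, one enantiomer drawn) | O=c1cc(OC)cc([C@H]2c3c(cc(C)oc3=O)O[C@@H]2c2ccc(OC)c(OC)c2)o1
F2 | step 3 | 3-[2-(3,4-dimethoxyphenyl)-1-(4-methoxy-2-oxo-2H-pyran-6-yl)ethenyl]-4-hydroxy-6-methyl-2H-pyran-2-one (E/Z mixture) | O=c1cc(OC)cc(C(=Cc2ccc(OC)c(OC)c2)c2c(O)cc(C)oc2=O)o1
F3 | step 3 | 3-[2-(3,4-dimethoxyphenyl)-1-(4-methoxy-2-oxo-2H-pyran-6-yl)ethenyl]-4-hydroxy-6-[2-hydroxy-2-(4-methoxyphenyl)ethyl]-2H-pyran-2-one (racemic, E/Z mixture) | O=c1cc(OC)cc(C(=Cc2ccc(OC)c(OC)c2)c2c(O)cc(CC(O)c3ccc(OC)cc3)oc2=O)o1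
F4 | step 3 | 3-[2-(3,4-dimethoxyphenyl)-1-(4-methoxy-2-oxo-2H-pyran-6-yl)ethenyl]-4-hydroxy-6-[(E)-2-(4-methoxyphenyl)ethenyl]-2H-pyran-2-one (E/Z mixture at the trisubstituted alkene) | O=c1cc(OC)cc(C(=Cc2ccc(OC)c(OC)c2)c2c(O)cc(/C=C/c3ccc(OC)cc3)oc2=O)o1
F0 | step 4 | none | none
F5 | step 5 | (2R,3R)-2-(3,4-dihydroxyphenyl)-3-(4-hydroxy-2-oxo-2H-pyran-6-yl)-6-[(E)-2-(4-hydroxyphenyl)ethenyl]-2,3-dihydro-4H-furo[3,2-c]pyran-4-one | O=c1cc(O)cc([C@@H]2c3c(cc(/C=C/c4ccc(O)cc4)oc3=O)O[C@H]2c2ccc(O)c(O)c2)o1
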